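- Start from a one-step world: starting material turns to target until the target share reaches 1. The runs refuse this, since they level off early.

| flask | starting material | catalyst | target | time |
|---|---|---|---|---|
| red | 250 mM | 2.50 mM |  |  |
| violet | 130 mM | 2.50 mM |  |  |
| ochre | 250 mM | 2.50 mM | 75.0 mM |  |
| amber | 250 mM | 3.70 mM |  |  |
| teal | 500 mM | 0.830 mM |  | 37 h |

| run | time / h | [target] / mM |
|---|---|---|
| red run | 4.6 | 35 |
| red run | 9.2 | 68 |
| red run | 14 | 89 |
| red run | 18 | 105 |
| red run | 23 | 119 |
| red run | 28 | 127 |
| red run | 32 | 128 |
| red run | 37 | 132 |
| violet run | 4.6 | 22 |
| violet run | 9.2 | 44 |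
| violet run | 14 | 54 |
| violet run | 18 | 70 |
| violet run | 23 | 67 |
| violet run | 28 | 82 |
| violet run | 32 | 82 |
| violet run | 37 | 83 |
| ochre run | 4.6 | 113 |
| ochre run | 9.2 | 135 |
| ochre run | 14 | 164 |
| ochre run | 18 | 180 |
| ochre run | 23 | 192 |
| ochre run | 28 | 203 |
| ochre run | 32 | 209 |
| ochre run | 37 | 209 |
| amber run | 4.6 | 49 |
| amber run | 9.2 | 95 |
| amber run | 14 | 122 |
| amber run | 18 | 139 |
| amber run | 23 | 157 |
| amber run | 28 | 157 |
| amber run | 32 | 159 |
| amber run | 37 | 158 |

(standard deviation of a reading: 3 mM)

1. how the opening rate goes with [starting material] round the charge of the red run: the exponent of the rate at two percent of starting material gone to target (one fixed amount of target, the same in the runs compared)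
2. how the opening rate goes with [catalyst] round the charge of the red run: the exponent of the rate at two percent of starting material gone to target
3. target in the teal run at 37 h, as a share of the starting material charged

- Overall: starting material -> target, with catalyst as catalyst.
- Constant volume, constant temperature.
- A reading of a species includes what of it is bound.
- An order is taken over about fifteen percent of the charge, up and down.

- Read the last red reading as a share of the charge: 52.8%. Ochre's last reading stands 53.6% of its charge above its added target, so treat added target as inert.
- Compare amber with red: the first reading rises by a factor 1.40, the last by 1.20, less than the first. So don't read the plateau as rate times a fixed catalyst lifetime.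
- Suppose instead that starting material leaves by two doors, the target and a first-order loss. Red then gives 1.12 for the plateau odds, the share made over the share not made, a selectivity factor averaged over the run.
- Take violet, at share 63.8%, with odds 1.77. These odds scale as the charge to the order minus 1, so my order in starting material reads 0.302.
- Take amber, with odds 1.72. Its catalyst exponent reads 1.09 from the odds and 0.858 from the first readings, so take 1.
- Scale to teal: the odds become 0.229, a plateau share of 18.6%.
- Reforge the weak link, that teal has levelled off by 37 h. Red closes its gap at 0.0787 h⁻¹, of which the loss door takes 0.0371 h⁻¹.
- Put the teal share back in: its clock is 0.0456 h⁻¹, so 81.5% of the plateau stands at 37 h. Commit to 15.2%.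
- The forecast, holding that “the catalyst dies”, gives 0.67, 0.95 and 15.5%, where my order in starting material is 0.302.
- The flask gives 0.32, 1.0 and 17.5%, so my teal share is lower by 2.3 percentage points.

    catalyst + starting material → target + catalyst (42.84 M⁻¹ h⁻¹)
    starting material → decomposed substrate (0.04320 h⁻¹)
    catalyst + starting material ⇌ idle catalyst-substrate complex, settled at all times (9.400 M⁻¹)

- Credit the low order to catalyst parked as idle catalyst-substrate complex: removing the parking lifts the order from 0.32 to 1.0. Parked, teal opens with the rate through the target door over the rate through the loss door at 0.144; the same flask without parking opens at 0.823, and there these opening odds stay the plateau odds. Run the rule on that second flask: its share is 45.1%, its clock 0.0788 h⁻¹, and at 37 h it reaches 42.7%. The simulated run without parking holds 42.7%.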